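Ring C is taken apart at three bonds, C4a–C4, C4–C3 and O1–C2. The feature exploited is that C4 carries nothing but its oxygen and bridges C4a of the persubstituted ring A to the C3=C2 enol ether carbons, so this one-carbon unit can enter as carbon monoxide. A single palladium-catalysed operation joins a hexasubstituted ring A iodide, CO and the ring B arylacetylene and closes the pyranone. The ring A partner is 2-iodo-3,4,5,6-tetramethoxyphenol, carried into the coupling as its O-acetate, which lowers the electron density at the C–I carbon and is shed in the flask. The C3 methoxy group follows by C3 lithiation, borylation–oxidation and O-methylation.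

Key step: step 6

Remark: the target, 3,5,6,7,8,2',4'-heptamethoxyflavone, has no stereocentre and no stereogenic double bond, so no step has to control configuration.

Step 1
Reactants: 1 3,4,5-trimethoxyphenol
Product: 2 2-bromo-3,4,5-trimethoxyphenol
Conditions: NBS (1.0 equiv), CH2Cl2, −78 → 0 °C, dark
Reagents that add atoms: N-bromosuccinimide, O=C1CCC(=O)N1Br
Why: Electrophilic aromatic bromination; the two free ring positions are equivalent, each ortho to the hydroxyl and para to a methoxy group, so one equivalent of NBS at low temperature should stop at a single monobromide.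

Step 2
Reactants: 2 2-bromo-3,4,5-trimethoxyphenol
Product: 3 2,3,4,5-tetramethoxyphenol
Conditions: NaOMe (28 % in MeOH, 6 equiv), CuBr (0.2 equiv), DMF, 100 °C, argon; then 1 M HCl, 0 °C
Reagents that add atoms: sodium methoxide, C[O-].[Na+]
Why: Ullmann-type copper-catalysed methoxylation of an aryl bromide, which is routine on ortho-bromophenolates and on bromides flanked by methoxy groups; air is excluded because the electron-rich phenolate is easily oxidised.

Step 3
Reactants: 3 2,3,4,5-tetramethoxyphenol
Product: 4 2-iodo-3,4,5,6-tetramethoxyphenol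
Conditions: NIS (1.05 equiv), dry MeCN, −10 → 0 °C, dark
Reagents that add atoms: N-iodosuccinimide, O=C1CCC(=O)N1I
Why: Electrophilic aromatic iodination; the only remaining C–H lies ortho to the hydroxyl and para to a methoxy group, so a mild iodonium source under dry, cold conditions should suffice and no regioisomer can form.

Step 4
Reactants: 4 2-iodo-3,4,5,6-tetramethoxyphenol
Product: 5 2-iodo-3,4,5,6-tetramethoxyphenyl acetate
Conditions: Ac2O (1.5 equiv), DMAP (cat.), pyridine, 0 °C → rt
Reagents that add atoms: acetic anhydride, CC(=O)OC(C)=O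
Why: DMAP-catalysed O-acylation of a phenol; the ester makes the ring less electron-rich, stops phenolate formation in the amine medium of step 6 and gives an air-stable, storable coupling partner.

Step 5
Reactants: 6 2,4-dimethoxybenzaldehyde
Product: 7 1-ethynyl-2,4-dimethoxybenzene
Conditions: dimethyl (1-diazo-2-oxopropyl)phosphonate (1.2 equiv), K2CO3 (2 equiv), MeOH, rt
Reagents that add atoms: dimethyl (1-diazo-2-oxopropyl)phosphonate (Ohira–Bestmann reagent), CC(=O)C(=[N+]=[N-])P(=O)(OC)OC
Why: Ohira–Bestmann homologation (olefination by the deacylated diazophosphonate, loss of N2 and 1,2-shift), a standard one-step conversion of non-enolisable aryl aldehydes into terminal alkynes under mild base.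

Step 6
Reactants: 5 2-iodo-3,4,5,6-tetramethoxyphenyl acetate; 7 1-ethynyl-2,4-dimethoxybenzene (1.5 equiv); 8 carbon monoxide
Product: 11 5,6,7,8,2',4'-hexamethoxyflavone, via ynone acetate 9 (not isolated), via enaminone 10 (not isolated)
Conditions: PdCl2(PPh3)2 (5 mol %), 1,3-bis(diphenylphosphino)propane (dppp, 5 mol %), CO (1 atm, balloon), Et2NH (solvent), 50 °C, no copper salt
Reagents that add atoms: carbon monoxide 8, [C-]#[O+] (listed above as reactant; supplies C4 and its oxygen); diethylamine, CCNCC (present only in intermediate 10, released on ring closure)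
Why: Zerovalent palladium, generated in the flask from PdCl2(PPh3)2, adds oxidatively to the C–I bond of 5, CO inserts to give an aroylpalladium iodide, and this takes up 7 as an amine-generated alkynyl ligand and reductively eliminates ynone 9, which sets C4a–C4 and C4–C3. Diethylamine then cleaves the aryl acetate, now activated by the ortho acyl group, by aminolysis and adds to the ynone in conjugate fashion to give enaminone 10, whose phenol attacks C2 and expels the amine, which sets O1–C2. The closest known reaction type is the copper-free carbonylative Sonogashira annulation of 2-iodophenols and 2-iodophenyl acetates with terminal arylacetylenes to flavones. Ring C is the only ring formed and closes in a six-membered mode, formally 6-endo-dig on the ynone and in practice a 6-endo-trig addition followed by elimination on 10; no stereocentre arises. Three selectivities are needed: CO uptake before alkynylation, favoured by the absence of copper, a CO-saturated medium and the fast migratory insertion of an electron-rich, di-ortho-substituted arylpalladium; alkyne rather than amine capture of the aroylpalladium, favoured by the two ortho substituents that screen the acyl carbon and by the excess of 7; and six-membered rather than five-membered closure, secured because in 10 only C2 is electrophilic while C3 has become nucleophilic. Ring A raises no regiochemical question because all six positions of 5 are occupied, and the acetate prevents phenolate formation before oxidative addition, the slowest event at this hindered carbon.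

Step 7
Reactants: 11 5,6,7,8,2',4'-hexamethoxyflavone
Product: 14 3-hydroxy-5,6,7,8,2',4'-hexamethoxyflavone, via 3-lithioflavone 12 (not isolated), via lithium borate 13 (not isolated)
Conditions: LiN(iPr)2 (1.3 equiv), THF, −78 °C; B(OMe)3 (3 equiv), −78 → 0 °C; AcOH, 30 % H2O2, 0 °C → rt
Reagents that add atoms: hydrogen peroxide, OO (the C3 oxygen); trimethyl borate, COB(OC)OC (in 13 only); lithium diisopropylamide, [Li+].CC(C)[N-]C(C)C (lithium in 12 and 13 only)
Why: Deprotonation of the flavone C3–H by a non-nucleophilic amide base at −78 °C (the carbonyl cannot enolise, and the C4 oxygen and the 2'-methoxy group can hold the lithium), electrophilic borylation and oxidative boron-to-oxygen 1,2-migration form an established sequence from flavones to flavonols.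

Step 8
Reactants: 14 3-hydroxy-5,6,7,8,2',4'-hexamethoxyflavone
Product: 15 3,5,6,7,8,2',4'-heptamethoxyflavone (target)
Conditions: MeI (3 equiv), K2CO3 (3 equiv), acetone, reflux
Reagents that add atoms: iodomethane, CI
Why: Williamson-type O-methylation; the 3-hydroxyl is the only acidic site left, and its hydrogen bond to the C4 carbonyl is overcome by K2CO3 in refluxing acetone.

Compound list
1 | 3,4,5-trimethoxyphenol | COc1cc(O)cc(OC)c1OC | starting material
2 | 2-bromo-3,4,5-trimethoxyphenol | COc1cc(O)c(Br)c(OC)c1OC | intermediate
3 | 2,3,4,5-tetramethoxyphenol | COc1cc(O)c(OC)c(OC)c1OC | intermediate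
4 | 2-iodo-3,4,5,6-tetramethoxyphenol | COc1c(O)c(I)c(OC)c(OC)c1OC | intermediate
5 | 2-iodo-3,4,5,6-tetramethoxyphenyl acetate | COc1c(OC(C)=O)c(I)c(OC)c(OC)c1OC | intermediate
6 | 2,4-dimethoxybenzaldehyde | COc1ccc(C=O)c(OC)c1 | starting material
7 | 1-ethynyl-2,4-dimethoxybenzene | C#Cc1ccc(OC)cc1OC | intermediate
8 | carbon monoxide | [C-]#[O+] | starting material
9 | 2-[3-(2,4-dimethoxyphenyl)prop-2-ynoyl]-3,4,5,6-tetramethoxyphenyl acetate (ynone acetate, not isolated) | COc1ccc(C#CC(=O)c2c(OC(C)=O)c(OC)c(OC)c(OC)c2OC)c(OC)c1 | intermediate
10 | 3-(diethylamino)-3-(2,4-dimethoxyphenyl)-1-(2-hydroxy-3,4,5,6-tetramethoxyphenyl)prop-2-en-1-one (enaminone, not isolated; push–pull alkene, geometry labile and not fixed) | CCN(CC)C(=CC(=O)c1c(O)c(OC)c(OC)c(OC)c1OC)c1ccc(OC)cc1OC | intermediate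
11 | 5,6,7,8,2',4'-hexamethoxyflavone = 2-(2,4-dimethoxyphenyl)-5,6,7,8-tetramethoxy-4H-chromen-4-one | COc1ccc(-c2cc(=O)c3c(OC)c(OC)c(OC)c(OC)c3o2)c(OC)c1 | intermediate
12 | 3-lithio-5,6,7,8,2',4'-hexamethoxyflavone (not isolated) | COc1ccc(-c2oc3c(OC)c(OC)c(OC)c(OC)c3c(=O)c2[Li])c(OC)c1 | intermediate
13 | lithium trimethoxy(5,6,7,8,2',4'-hexamethoxyflavon-3-yl)borate (not isolated) | [Li+].COc1ccc(-c2oc3c(OC)c(OC)c(OC)c(OC)c3c(=O)c2[B-](OC)(OC)OC)c(OC)c1 | intermediate
14 | 3-hydroxy-5,6,7,8,2',4'-hexamethoxyflavone | COc1ccc(-c2oc3c(OC)c(OC)c(OC)c(OC)c3c(=O)c2O)c(OC)c1 | intermediate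
15 | 3,5,6,7,8,2',4'-heptamethoxyflavone = 2-(2,4-dimethoxyphenyl)-3,5,6,7,8-pentamethoxy-4H-chromen-4-one | COc1ccc(-c2oc3c(OC)c(OC)c(OC)c(OC)c3c(=O)c2OC)c(OC)c1 | target

Total step count: 8.
Longest linear sequence: 7 steps (1 → 2 → 3 → 4 → 5 → 11 → 14 → 15). Step 5 is the only step of the second branch.

Steps most likely to fail

Step 6.
- What may go wrong: oxidative addition at the di-ortho-substituted, electron-rich C–I carbon may be too slow. The aroylpalladium species may be intercepted by diethylamine instead of the alkyne. Coupling may also occur without CO uptake.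
- Fallback: it gives up CO as the C4 source, sets out from 3 and returns at 11.
- C-Acetylation of 3 at its only free position (Ac2O, BF3·OEt2, 70 °C, Friedel–Crafts/Fries type) should give 1-(2-hydroxy-3,4,5,6-tetramethoxyphenyl)ethan-1-one F1.
- Claisen–Schmidt condensation of F1 with aldehyde 6 (KOH, EtOH, rt) should give (E)-3-(2,4-dimethoxyphenyl)-1-(2-hydroxy-3,4,5,6-tetramethoxyphenyl)prop-2-en-1-one F2.
- Oxidative cyclisation of F2 with catalytic I2 in DMSO at 120 °C should deliver 11.

Step 2.
- What may go wrong: reductive loss of bromine may compete with substitution, and the hot phenolate may degrade oxidatively.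
- Fallback: it postpones the halogen-to-methoxy exchange until the ring belongs to the electron-poor chromone, where this exchange is well known at C8. It sets out from 2 and returns at 11 in the same number of operations.
- Iodination of 2 (NIS, MeCN, 0 °C) should give 2-bromo-6-iodo-3,4,5-trimethoxyphenol F3.
- Acetylation (Ac2O, pyridine) should give 2-bromo-6-iodo-3,4,5-trimethoxyphenyl acetate F4.
- Annulation of F4 with 7 and 8 under the conditions of step 6 should engage only the C–I bond and give 8-bromo-2-(2,4-dimethoxyphenyl)-5,6,7-trimethoxy-4H-chromen-4-one F5.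
- Treatment of F5 with NaOMe and CuBr in DMF/MeOH at 100 °C, then acidic work-up to re-close any opened pyranone, should give 11.

Step 7.
- What may go wrong: deprotonation may be incomplete or misdirected, since the ring B C3'–H between two methoxy groups competes. The C3 anion may also fragment by expulsion of the ring phenoxide if the temperature rises before borylation.
- Fallback: it replaces anion chemistry by electrophilic oxygen transfer, sets out from 11 and returns at 14.
- Dimethyldioxirane (acetone solution, CH2Cl2, 0 °C) should epoxidise the C2=C3 enol ether bond to give racemic 1a-(2,4-dimethoxyphenyl)-3,4,5,6-tetramethoxy-1a,7a-dihydro-7H-oxireno[2,3-b]chromen-7-one F6.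
- A trace of p-TsOH should then open and tautomerise F6 to flavonol 14.

Further compounds
F1 | step 6 | 1-(2-hydroxy-3,4,5,6-tetramethoxyphenyl)ethan-1-one | CC(=O)c1c(O)c(OC)c(OC)c(OC)c1OC
F2 | step 6 | (E)-3-(2,4-dimethoxyphenyl)-1-(2-hydroxy-3,4,5,6-tetramethoxyphenyl)prop-2-en-1-one | COc1ccc(/C=C/C(=O)c2c(O)c(OC)c(OC)c(OC)c2OC)c(OC)c1
F3 | step 2 | 2-bromo-6-iodo-3,4,5-trimethoxyphenol | COc1c(I)c(O)c(Br)c(OC)c1OC
F4 | step 2 | 2-bromo-6-iodo-3,4,5-trimethoxyphenyl acetate | COc1c(I)c(OC(C)=O)c(Br)c(OC)c1OC
F5 | step 2 | 8-bromo-2-(2,4-dimethoxyphenyl)-5,6,7-trimethoxy-4H-chromen-4-one | COc1ccc(-c2cc(=O)c3c(OC)c(OC)c(OC)c(Br)c3o2)c(OC)c1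
F6 | step 7 | 1a-(2,4-dimethoxyphenyl)-3,4,5,6-tetramethoxy-1a,7a-dihydro-7H-oxireno[2,3-b]chromen-7-one (racemic, cis ring fusion, one enantiomer drawn) | COc1ccc([C@@]23O[C@@H]2C(=O)c2c(OC)c(OC)c(OC)c(OC)c2O3)c(OC)c1
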